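**Assumption:** the target has no stereocentre, so it is one achiral compound. The only stereochemical element in the route is the E geometry of 7–9. The transient stereocentres of 11–14 form as racemic diastereomer mixtures and disappear on aromatisation.

## Retrosynthetic overview

1. Target 18 ⇐ methyl salicylate 16 by ester hydrolysis.
2. 16 ⇐ cyclohexenone β-keto ester 13 by bromination/dehydrobromination (aromatisation).
3. 13 ⇐ methyl acetoacetate 10 + (E)-13-phenyltridec-2-enal 9: intermolecular Michael addition forms the bond that becomes C1–C6 of the arene, then intramolecular aldol condensation closes the ring.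
4. 9 ⇐ 11-phenylundecanal 5 (Horner–Wadsworth–Emmons, reduction, allylic oxidation); 5 ⇐ iodobenzene 1 + undec-10-yn-1-ol 2 (Sonogashira, hydrogenation, oxidation).
5. Ring order: the terminal phenyl ring is bought; the salicylate ring is the only ring formed, built in step 7 and aromatised in step 8.

## Route

**Step 1**
Reactants: 1 iodobenzene; 2 undec-10-yn-1-ol
Product: 3 11-phenylundec-10-yn-1-ol
Conditions: PdCl2(PPh3)2 (2 mol %), CuI (4 mol %), Et3N (3 equiv), THF, rt, N2
Reagents that add atoms: none
Why: Sonogashira coupling; the divalent palladium precatalyst is reduced in the flask to zerovalent palladium, which inserts into the C–I bond and couples with the copper acetylide, and the free alcohol is tolerated.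

**Step 2**
Reactants: 3 11-phenylundec-10-yn-1-ol
Product: 4 11-phenylundecan-1-ol
Conditions: H2 (1 atm), 10% Pd/C, EtOAc, rt
Reagents that add atoms: none
Why: Catalytic hydrogenation reduces the alkyne fully to the alkane, and nothing else in the molecule is reducible or hydrogenolysable.

**Step 3**
Reactants: 4 11-phenylundecan-1-ol
Product: 5 11-phenylundecanal
Conditions: TEMPO (10 mol %), PhI(OAc)2 (1.1 equiv), CH2Cl2, rt
Reagents that add atoms: none
Why: Oxoammonium-mediated (TEMPO/PhI(OAc)2) oxidation of a primary alcohol stops cleanly at the aldehyde under anhydrous conditions.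

**Step 4**
Reactants: 5 11-phenylundecanal; 6 triethyl phosphonoacetate
Product: 7 ethyl (E)-13-phenyltridec-2-enoate
Conditions: NaH (1.15 equiv), THF, 0 °C → rt
Reagents that add atoms: none
Why: Horner–Wadsworth–Emmons olefination with a stabilised phosphonate anion gives the E-enoate under thermodynamic control.

**Step 5**
Reactants: 7 ethyl (E)-13-phenyltridec-2-enoate
Product: 8 (E)-13-phenyltridec-2-en-1-ol
Conditions: i-Bu2AlH (2.3 equiv), CH2Cl2, −78 → 0 °C; aq. potassium sodium tartrate (KNaC4H4O6)
Reagents that add atoms: none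
Why: DIBAL-H reduces the enoate by 1,2-hydride delivery to the allylic alcohol without touching the alkene, so the E geometry is kept.

**Step 6**
Reactants: 8 (E)-13-phenyltridec-2-en-1-ol
Product: 9 (E)-13-phenyltridec-2-enal
Conditions: activated MnO2 (15 equiv), CH2Cl2, rt
Reagents that add atoms: none
Why: MnO2 allylic oxidation is selective for the allylic alcohol and gives the E-enal without over-oxidation.

**Step 7**
Reactants: 9 (E)-13-phenyltridec-2-enal; 10 methyl acetoacetate
Product: 13 methyl 2-oxo-6-(10-phenyldecyl)cyclohex-3-ene-1-carboxylate, via Michael adduct 11 (not isolated), via cyclic aldol 12 (not isolated)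
Conditions: NaOMe (0.15 equiv), MeOH, 0 °C → rt, 16 h; then AcOH quench, p-TsOH·H2O (5 mol %), toluene, reflux (Dean–Stark)
Reagents that add atoms: none
Why: Michael addition of the soft β-keto ester enolate to the enal β-carbon, then intramolecular aldol of the methyl ketone onto the aldehyde and acid-driven dehydration (Robinson-type annulation); the only feasible ring is six-membered, and the C1/C6 stereocentres form as a racemic mixture that step 8 erases.

**Step 8**
Reactants: 13 methyl 2-oxo-6-(10-phenyldecyl)cyclohex-3-ene-1-carboxylate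
Product: 16 methyl 2-hydroxy-6-(10-phenyldecyl)benzoate, via bromo keto ester 14 (not isolated), via dienone tautomer 15 (not isolated)
Conditions: Br2 (1.0 equiv), AcOH, 15 °C, dark, 1 h; then reflux, 6 h
Reagents that add atoms: none
Why: α-Bromination at the doubly activated C1 followed by thermal dehydrobromination gives a cyclohexadienone that tautomerises to the phenol, driven by aromatisation; the isolated phenyl ring does not react with Br2 without a Lewis acid.

**Step 9**
Reactants: 16 methyl 2-hydroxy-6-(10-phenyldecyl)benzoate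
Product: 18 2-hydroxy-6-(10-phenyldecyl)benzoic acid, via dipotassium salt 17 (not isolated)
Conditions: KOH (10 equiv), DMSO–H2O (4:1), 90 °C; then 1 M HCl, 0 °C, pH 2
Reagents that add atoms: potassium hydroxide, [K+].[OH-]
Why: Saponification by acyl–oxygen cleavage under forcing conditions overcomes the hindrance of the 2,6-disubstituted benzoate, and cold acidification releases the acid without decarboxylation.

## Compound list

1 | iodobenzene | Ic1ccccc1 | starting material
2 | undec-10-yn-1-ol | C#CCCCCCCCCCO | starting material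
3 | 11-phenylundec-10-yn-1-ol | OCCCCCCCCCC#Cc1ccccc1 | intermediate
4 | 11-phenylundecan-1-ol | OCCCCCCCCCCCc1ccccc1 | intermediate
5 | 11-phenylundecanal | O=CCCCCCCCCCCc1ccccc1 | intermediate
6 | triethyl phosphonoacetate | CCOC(=O)CP(=O)(OCC)OCC | starting material
7 | ethyl (E)-13-phenyltridec-2-enoate | CCOC(=O)/C=C/CCCCCCCCCCc1ccccc1 | intermediate
8 | (E)-13-phenyltridec-2-en-1-ol | OC/C=C/CCCCCCCCCCc1ccccc1 | intermediate
9 | (E)-13-phenyltridec-2-enal | O=C/C=C/CCCCCCCCCCc1ccccc1 | intermediate
10 | methyl acetoacetate (methyl 3-oxobutanoate) | COC(=O)CC(C)=O | starting material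
11 | methyl 2-acetyl-5-oxo-3-(10-phenyldecyl)pentanoate (Michael adduct, stereoisomer mixture) | COC(=O)C(C(C)=O)C(CC=O)CCCCCCCCCCc1ccccc1 | intermediate (not isolated)
12 | methyl 4-hydroxy-2-oxo-6-(10-phenyldecyl)cyclohexane-1-carboxylate (cyclic aldol, stereoisomer mixture) | COC(=O)C1C(=O)CC(O)CC1CCCCCCCCCCc1ccccc1 | intermediate (not isolated)
13 | methyl 2-oxo-6-(10-phenyldecyl)cyclohex-3-ene-1-carboxylate (racemic, diastereomer mixture) | COC(=O)C1C(=O)C=CCC1CCCCCCCCCCc1ccccc1 | intermediate
14 | methyl 1-bromo-2-oxo-6-(10-phenyldecyl)cyclohex-3-ene-1-carboxylate (stereoisomer mixture) | COC(=O)C1(Br)C(=O)C=CCC1CCCCCCCCCCc1ccccc1 | intermediate (not isolated)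
15 | methyl 6-oxo-2-(10-phenyldecyl)cyclohexa-1,4-diene-1-carboxylate | COC(=O)C1=C(CCCCCCCCCCc2ccccc2)CC=CC1=O | intermediate (not isolated)
16 | methyl 2-hydroxy-6-(10-phenyldecyl)benzoate | COC(=O)c1c(O)cccc1CCCCCCCCCCc1ccccc1 | intermediate
17 | dipotassium 2-oxido-6-(10-phenyldecyl)benzoate | [K+].[K+].[O-]C(=O)c1c([O-])cccc1CCCCCCCCCCc1ccccc1 | intermediate (not isolated)
18 | 2-hydroxy-6-(10-phenyldecyl)benzoic acid | O=C(O)c1c(O)cccc1CCCCCCCCCCc1ccccc1 | target

## Summary

Total step count: 9.
Longest linear sequence: 9 steps (1/2 → 18); compounds 6 and 10 are bought.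

**Steps most likely to fail, and fallbacks**

Step 7 (Michael/aldol annulation). The enal can oligomerise under alkoxide, or react at the carbonyl (Knoevenagel) instead of at the β-carbon. The fallback sets out from aldehyde 5 and comes back at ester 16, bypassing steps 4–8 by using an acceptor already at the arene oxidation level. Homologation of 5 with dimethyl (1-diazo-2-oxopropyl)phosphonate (K2CO3, MeOH, rt) gives 12-phenyldodec-1-yne F1. Deprotonation with n-BuLi (THF, −78 °C) and formylation with DMF (quench into aq. KH2PO4) gives 13-phenyltridec-2-ynal F2. Michael addition of methyl acetoacetate 10 to F2 (NaOMe, MeOH, 0 °C → rt) gives methyl 2-acetyl-5-oxo-3-(10-phenyldecyl)pent-3-enoate F3 (not isolated). Its intramolecular aldol gives methyl 4-hydroxy-2-oxo-6-(10-phenyldecyl)cyclohex-5-ene-1-carboxylate F4 (not isolated). Dehydration gives methyl 2-oxo-6-(10-phenyldecyl)cyclohexa-3,5-diene-1-carboxylate F5 (not isolated), the keto tautomer of 16, which enolises to 16 with no oxidation step.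

Step 8 (aromatisation). Excess bromine could brominate the newly formed phenol ring, and hot HBr/AcOH could attack the ester. The fallback sets out from 13 and comes back at 16, replacing bromination/E2 with a selenoxide syn-elimination. PhSeCl and pyridine (CH2Cl2, 0 °C → rt) give methyl 2-oxo-6-(10-phenyldecyl)-1-(phenylselanyl)cyclohex-3-ene-1-carboxylate F6. Oxidation with 30% H2O2 (CH2Cl2, 0 °C → rt) gives methyl 2-oxo-6-(10-phenyldecyl)-1-(phenylseleninyl)cyclohex-3-ene-1-carboxylate F7 (not isolated). F7 eliminates across C1–C6 at room temperature to dienone 15, which tautomerises to 16 under neutral, acid-free conditions.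

Step 9 (hydrolysis of the hindered ester). Attack at the carbonyl flanked by two ortho substituents may stall, and harsher forcing invites decarboxylation. The fallback sets out from 16 and comes back at 18, cleaving the O–methyl bond instead of the acyl–oxygen bond. LiI (5 equiv) in refluxing pyridine dealkylates the unhindered methyl carbon by SN2 and gives lithium 2-hydroxy-6-(10-phenyldecyl)benzoate F8 (not isolated). Cold 1 M HCl then converts F8 into 18.

## Further compounds

F1 | step 7 | 12-phenyldodec-1-yne | C#CCCCCCCCCCCc1ccccc1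
F2 | step 7 | 13-phenyltridec-2-ynal | O=CC#CCCCCCCCCCCc1ccccc1
F3 | step 7 | methyl 2-acetyl-5-oxo-3-(10-phenyldecyl)pent-3-enoate | COC(=O)C(C(C)=O)C(=CC=O)CCCCCCCCCCc1ccccc1
F4 | step 7 | methyl 4-hydroxy-2-oxo-6-(10-phenyldecyl)cyclohex-5-ene-1-carboxylate | COC(=O)C1C(=O)CC(O)C=C1CCCCCCCCCCc1ccccc1
F5 | step 7 | methyl 2-oxo-6-(10-phenyldecyl)cyclohexa-3,5-diene-1-carboxylate | COC(=O)C1C(=O)C=CC=C1CCCCCCCCCCc1ccccc1
F6 | step 8 | methyl 2-oxo-6-(10-phenyldecyl)-1-(phenylselanyl)cyclohex-3-ene-1-carboxylate | COC(=O)C1([Se]c2ccccc2)C(=O)C=CCC1CCCCCCCCCCc1ccccc1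
F7 | step 8 | methyl 2-oxo-6-(10-phenyldecyl)-1-(phenylseleninyl)cyclohex-3-ene-1-carboxylate | COC(=O)C1([Se](=O)c2ccccc2)C(=O)C=CCC1CCCCCCCCCCc1ccccc1
F8 | step 9 | lithium 2-hydroxy-6-(10-phenyldecyl)benzoate | [Li+].[O-]C(=O)c1c(O)cccc1CCCCCCCCCCc1ccccc1
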